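**Retrosynthetic overview**
- The target is guibourtinidol-(4α→6)-fisetinidol; the last step removes three benzyl ethers by hydrogenolysis.
- Key disconnection: the interflavanyl C4–C6 bond, made photochemically from a 7-hydroxyflavan-3,4-diol (upper unit) through its p-quinone methide and a fisetinidol nucleophile; C4 is set by C2/C3 of the upper unit.
- The labile 3,4-diol is made in the same telescoped operation by DDQ benzylic hydroxylation of the upper flavan-3-ol and is not isolated.
- Ring C of each unit is closed (lower unit first, then upper) by acid-mediated SN1 O1–C2 cycloetherification of a 1,3-diarylpropane-1,2-diol, C2 trans to C3; rings A and B are bought as aryl halides or Grignard reagent.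
- Both diols come from one Weinreb amide, made by cuprate opening of methyl (S)-glycidate (the only source of chirality) and amidation, then aryl Grignard addition.

Assumption: the SMILES is read as (2R,3S,4R) in the upper and (2R,3S) in the lower unit, and the four building blocks marked as starting materials in the compound list are bought.

**Step 1**
Reactants: 1 4-bromoresorcinol
Product: 2 1-bromo-2,4-bis(methoxymethoxy)benzene
Conditions: MOMCl (2.5 equiv), iPr2NEt (3 equiv), CH2Cl2, 0 °C → rt
Reagents that add atoms: chloromethyl methyl ether (MOMCl), COCCl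
Why: Double O-alkylation of the phenols (MOM acetal protection) masks ring A for the organometallic steps and is removed later in the acid step that closes ring C; no stereocenter is involved.

**Step 2**
Reactants: 2 1-bromo-2,4-bis(methoxymethoxy)benzene; 3 methyl (S)-glycidate
Product: 5 methyl (2S)-3-[2,4-bis(methoxymethoxy)phenyl]-2-hydroxypropanoate, via aryl Grignard reagent 4 (not isolated)
Conditions: Mg, THF, 40 °C; then CuI (10 mol %), 3 (0.8 equiv), THF, −40 → −20 °C; aq NH4Cl
Reagents that add atoms: none
Why: Copper-catalysed SN2 opening of the epoxide at its CH2 terminus by the aryl Grignard reagent (cuprate epoxide opening) outpaces ester addition at low temperature and leaves the purchased stereocenter untouched; it becomes C3 of both flavan units.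

**Step 3**
Reactants: 5 methyl (2S)-3-[2,4-bis(methoxymethoxy)phenyl]-2-hydroxypropanoate
Product: 6 (2S)-3-[2,4-bis(methoxymethoxy)phenyl]-2-hydroxy-N-methoxy-N-methylpropanamide
Conditions: MeNHOMe·HCl (1.5 equiv), iPrMgCl (4.0 equiv), THF, −20 °C, 1 h; aq NH4Cl
Reagents that add atoms: N,O-dimethylhydroxylamine hydrochloride (MeNHOMe·HCl), CNOC.Cl
Why: Ester aminolysis by the chloromagnesium amide made in the flask (Weinreb amide formation) proceeds with the α-hydroxyl held as its magnesium alkoxide, so the stereocenter does not epimerise, and this one isolated amide feeds both flavan units.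

**Step 4**
Reactants: 6 (2S)-3-[2,4-bis(methoxymethoxy)phenyl]-2-hydroxy-N-methoxy-N-methylpropanamide; 7 4-bromo-1,2-bis(benzyloxy)benzene
Product: 9 (2S)-1-[3,4-bis(benzyloxy)phenyl]-3-[2,4-bis(methoxymethoxy)phenyl]-2-hydroxypropan-1-one, via aryl Grignard reagent 8 (not isolated)
Conditions: 7, Mg, THF, 40 °C; separately 6, iPrMgCl (1.0 equiv), THF, −20 °C; then 8 (1.5 equiv), −20 → 0 °C; aq NH4Cl
Reagents that add atoms: none
Why: Single aryl Grignard addition to the Weinreb amide (Weinreb ketone synthesis) stops at the ketone because the magnesium chelate only collapses on work-up, and prior deprotonation of the hydroxyl with iPrMgCl spares the aryl reagent and keeps the α-carbon as its alkoxide.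

**Step 5**
Reactants: 9 (2S)-1-[3,4-bis(benzyloxy)phenyl]-3-[2,4-bis(methoxymethoxy)phenyl]-2-hydroxypropan-1-one
Product: 12 3',4'-di-O-benzylfisetinidol [(2R,3S)-2-[3,4-bis(benzyloxy)phenyl]chromane-3,7-diol], via diol 10 (not isolated), via tetraol 11 (not isolated)
Conditions: NaBH4, THF/MeOH, 0 °C; then HCl (0.5 M in MeOH, substrate 0.02 M), 40 °C
Reagents that add atoms: none
Why: Ketone reduction (new carbinol configuration irrelevant) is followed by acid cleavage of both MOM acetals and SN1 cycloetherification, in which the p-alkoxybenzylic cation is trapped by the ortho phenol through the A(1,3)-minimised chair-like transition state with 2-aryl and 3-OH trans, so the purchased C3 sets C2 as R (minor 2,3-cis epimer removed by chromatography).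

**Step 6**
Reactants: 6 (2S)-3-[2,4-bis(methoxymethoxy)phenyl]-2-hydroxy-N-methoxy-N-methylpropanamide; 13 4-(benzyloxy)phenylmagnesium bromide (1.0 M in THF)
Product: 14 (2S)-1-[4-(benzyloxy)phenyl]-3-[2,4-bis(methoxymethoxy)phenyl]-2-hydroxypropan-1-one
Conditions: iPrMgCl (1.0 equiv), THF, −20 °C; then 13 (1.5 equiv), −20 → 0 °C; aq NH4Cl
Reagents that add atoms: none
Why: Same Weinreb ketone synthesis as step 4, now with the ring B reagent of the upper unit; the α-stereocenter is again protected as its magnesium alkoxide.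

**Step 7**
Reactants: 14 (2S)-1-[4-(benzyloxy)phenyl]-3-[2,4-bis(methoxymethoxy)phenyl]-2-hydroxypropan-1-one
Product: 17 4'-O-benzylguibourtinidol [(2R,3S)-2-[4-(benzyloxy)phenyl]chromane-3,7-diol], via diol 15 (not isolated), via triol 16 (not isolated)
Conditions: NaBH4, THF/MeOH, 0 °C; then HCl (0.5 M in MeOH, substrate 0.02 M), 40 °C
Reagents that add atoms: none
Why: Same reduction, MOM cleavage and SN1 cycloetherification as step 5, with C2 (R) set trans to the purchased C3 through the same chair-like transition state; the benzyl ether on ring B survives.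

**Step 8**
Reactants: 17 4'-O-benzylguibourtinidol; 12 3',4'-di-O-benzylfisetinidol
Product: 20 4'-O-benzylguibourtinidol-(4α→6)-3',4'-di-O-benzylfisetinidol, via quinone methide 18 (not isolated), via triol 19 (not isolated)
Conditions: DDQ (1.05 equiv), NaHCO3, MeCN/H2O (9:1), 0 °C, 20 min; short pad of basic Al2O3 (retains the spent oxidant); then 12 (4 equiv), dilution to 10 mM in MeCN/H2O (2:1), NaH2PO4/Na2HPO4 (pH 7, 5 mM), hν (300 nm, quartz flow coil), Ar, 15 °C
Reagents that add atoms: none
Why: Proposed new method: DDQ dehydrogenates the p-alkylphenol of 17 (7-OH para to C4a) to p-quinone methide 18, which water hydrates at C4 to the labile flavan-3,4-diol 19 (both C4 epimers; the established DDQ C4-functionalisation of flavan-3-ols, with the benzyl ether keeping ring B from oxidation at C2), and once the oxidant is filtered off so that 12 never meets it, 300 nm excitation of the ring A phenol of 19 triggers water-relayed excited-state proton transfer from 7-OH with loss of the benzylic 4-OH (photodehydration), regenerating 18 at low stationary concentration under neutral conditions, where it is captured irreversibly at C4 by the least hindered activated carbon of 12 (C6, ortho to 7-OH and para to O1) from the α face, anti to the 3-OH of the half-chair with the 2-aryl group equatorial, which sets C4 as R (3,4-trans) under control of C2/C3, while hydration or O-alkylation of 18 only returns p-hydroxybenzyl alcohols or ethers that are re-excited and recycled; the closest known reaction types are photodehydration of hydroxybenzyl alcohols to quinone methides with trapping by O- and S-nucleophiles and the acid-mediated flavan-3,4-diol–flavan-3-ol condensation, neither shown photochemically for an interflavanyl C–C bond.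

**Step 9**
Reactants: 20 4'-O-benzylguibourtinidol-(4α→6)-3',4'-di-O-benzylfisetinidol
Product: 21 guibourtinidol-(4α→6)-fisetinidol (target)
Conditions: H2 (1 atm), Pd(OH)2/C, EtOAc/MeOH, rt
Reagents that add atoms: none
Why: Hydrogenolysis of the three benzyl aryl ethers under neutral conditions leaves the interflavanyl bond, ring C ethers and all five stereocenters untouched.

**Compound list**
1 | 4-bromoresorcinol (4-bromobenzene-1,3-diol) | Oc1ccc(Br)c(O)c1 | starting material
2 | 1-bromo-2,4-bis(methoxymethoxy)benzene | COCOc1ccc(Br)c(OCOC)c1 | intermediate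
3 | methyl (S)-glycidate [methyl (2S)-oxirane-2-carboxylate] | COC(=O)[C@@H]1CO1 | starting material
4 | [2,4-bis(methoxymethoxy)phenyl]magnesium bromide | COCOc1ccc([Mg]Br)c(OCOC)c1 | intermediate
5 | methyl (2S)-3-[2,4-bis(methoxymethoxy)phenyl]-2-hydroxypropanoate | COC(=O)[C@@H](O)Cc1ccc(OCOC)cc1OCOC | intermediate
6 | (2S)-3-[2,4-bis(methoxymethoxy)phenyl]-2-hydroxy-N-methoxy-N-methylpropanamide (Weinreb amide) | CON(C)C(=O)[C@@H](O)Cc1ccc(OCOC)cc1OCOC | intermediate
7 | 4-bromo-1,2-bis(benzyloxy)benzene | Brc1ccc(OCc2ccccc2)c(OCc2ccccc2)c1 | starting material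
8 | [3,4-bis(benzyloxy)phenyl]magnesium bromide | Br[Mg]c1ccc(OCc2ccccc2)c(OCc2ccccc2)c1 | intermediate
9 | (2S)-1-[3,4-bis(benzyloxy)phenyl]-3-[2,4-bis(methoxymethoxy)phenyl]-2-hydroxypropan-1-one | O=C([C@@H](O)Cc1ccc(OCOC)cc1OCOC)c1ccc(OCc2ccccc2)c(OCc2ccccc2)c1 | intermediate
10 | (2S)-1-[3,4-bis(benzyloxy)phenyl]-3-[2,4-bis(methoxymethoxy)phenyl]propane-1,2-diol, both C1 epimers | OC([C@@H](O)Cc1ccc(OCOC)cc1OCOC)c1ccc(OCc2ccccc2)c(OCc2ccccc2)c1 | intermediate
11 | (2S)-1-[3,4-bis(benzyloxy)phenyl]-3-(2,4-dihydroxyphenyl)propane-1,2-diol, both C1 epimers | OC([C@@H](O)Cc1ccc(O)cc1O)c1ccc(OCc2ccccc2)c(OCc2ccccc2)c1 | intermediate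
12 | 3',4'-di-O-benzylfisetinidol, (2R,3S)-2-[3,4-bis(benzyloxy)phenyl]chromane-3,7-diol (2,3-trans) | Oc1ccc2c(c1)O[C@H](c1ccc(OCc3ccccc3)c(OCc3ccccc3)c1)[C@@H](O)C2 | intermediate
13 | 4-(benzyloxy)phenylmagnesium bromide | Br[Mg]c1ccc(OCc2ccccc2)cc1 | starting material
14 | (2S)-1-[4-(benzyloxy)phenyl]-3-[2,4-bis(methoxymethoxy)phenyl]-2-hydroxypropan-1-one | O=C([C@@H](O)Cc1ccc(OCOC)cc1OCOC)c1ccc(OCc2ccccc2)cc1 | intermediate
15 | (2S)-1-[4-(benzyloxy)phenyl]-3-[2,4-bis(methoxymethoxy)phenyl]propane-1,2-diol, both C1 epimers | OC([C@@H](O)Cc1ccc(OCOC)cc1OCOC)c1ccc(OCc2ccccc2)cc1 | intermediate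
16 | (2S)-1-[4-(benzyloxy)phenyl]-3-(2,4-dihydroxyphenyl)propane-1,2-diol, both C1 epimers | OC([C@@H](O)Cc1ccc(O)cc1O)c1ccc(OCc2ccccc2)cc1 | intermediate
17 | 4'-O-benzylguibourtinidol, (2R,3S)-2-[4-(benzyloxy)phenyl]chromane-3,7-diol (2,3-trans) | Oc1ccc2c(c1)O[C@H](c1ccc(OCc3ccccc3)cc1)[C@@H](O)C2 | intermediate
18 | (2R,3S)-2-[4-(benzyloxy)phenyl]-3-hydroxy-2,3-dihydro-7H-chromen-7-one (ring A p-quinone methide, C4=C4a) | O=C1C=CC2=C[C@H](O)[C@@H](c3ccc(OCc4ccccc4)cc3)OC2=C1 | intermediate
19 | 4'-O-benzylleucoguibourtinidin, (2R,3S)-2-[4-(benzyloxy)phenyl]chromane-3,4,7-triol, both C4 epimers | Oc1ccc2c(c1)O[C@H](c1ccc(OCc3ccccc3)cc1)[C@@H](O)C2O | intermediate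
20 | (2R,3S,4R)-2-[4-(benzyloxy)phenyl]-4-[(2R,3S)-2-[3,4-bis(benzyloxy)phenyl]-3,7-dihydroxychroman-6-yl]chromane-3,7-diol | c1ccccc1COc1ccc([C@H]2Oc3cc(O)ccc3[C@@H](c3cc4c(cc3O)O[C@H](c3ccc(OCc5ccccc5)c(OCc5ccccc5)c3)[C@@H](O)C4)[C@@H]2O)cc1 | intermediate
21 | guibourtinidol-(4α→6)-fisetinidol, (2R,3S,4R)-4-[(2R,3S)-2-(3,4-dihydroxyphenyl)-3,7-dihydroxychroman-6-yl]-2-(4-hydroxyphenyl)chromane-3,7-diol | Oc1ccc([C@H]2Oc3cc(O)ccc3[C@@H](c3cc4c(cc3O)O[C@H](c3ccc(O)c(O)c3)[C@@H](O)C4)[C@@H]2O)cc1 | target

**Step count**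
Total: 9 steps. Longest linear sequence: 7 steps (steps 1, 2, 3, 6, 7, 8, 9).

**Steps most likely to fail**

Step 8 (the proposed DDQ hydroxylation and photochemical coupling). Risks:
- over-oxidation of 19 to the 4-ketone, or capture of 18 by ring A of unreacted 17 in the DDQ stage;
- low quantum efficiency of quinone methide formation;
- self-condensation of 19 through its own ring A;
- mixtures at C4 (3,4-trans expected to dominate, roughly 3:1) and at C6 versus C8 of 12;
- photocleavage of the O1–C2 bond (C2 epimerisation) or of benzyl ethers on long irradiation.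

Fallback with known chemistry: set out from 17, run only the DDQ stage of step 8 and isolate 19 by extractive work-up (EtOAc/aq NaHCO3). Treat 19 with phenylmethanethiol in AcOH at rt to give the thioether 4-(benzylsulfanyl)-4'-O-benzylguibourtinidol F1. F1 is then activated with AgBF4 in THF at 0 °C in the presence of 12 (thiophilic Lewis acid interflavanyl coupling of 4-benzylsulfanylflavan-3-ols). This comes back to the route at 20.

Step 6 (aryl Grignard addition to the unprotected α-hydroxy Weinreb amide; step 4 is its twin). Risks: incomplete addition to the chelated alkoxide and α-ketol isomerisation or epimerisation of 14 on work-up.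

Fallback: set out from 5 and silylate it (TBSCl, imidazole, DMF) to methyl (2S)-3-[2,4-bis(methoxymethoxy)phenyl]-2-[(tert-butyldimethylsilyl)oxy]propanoate F2. F2 is reduced with iBu2AlH (1.1 equiv, CH2Cl2, −78 °C) to the aluminium hemiacetal and treated in the same flask with 13 (−78 → 0 °C) to give (2S)-1-[4-(benzyloxy)phenyl]-3-[2,4-bis(methoxymethoxy)phenyl]-2-[(tert-butyldimethylsilyl)oxy]propan-1-ol F3 (both C1 epimers). F3 bypasses 6, 14 and the borohydride stage, enters the HCl/MeOH stage of step 7 (which also removes the silyl ether), and comes back to the route at 17.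

Step 2 (cuprate opening of an epoxy ester). Risks: sluggish formation of 4 from the ortho-oxygenated bromide and attack of 4 on the ester carbonyl of 3 or of product 5.

Fallback: set out from 2, convert it into 4 as in step 2, and add it (CuI 10 mol %, THF, −30 → 0 °C) to (R)-glycidol that has first been deprotonated with iPrMgCl (1.0 equiv). This ester-free epoxide opening gives (2S)-3-[2,4-bis(methoxymethoxy)phenyl]propane-1,2-diol F4. F4 is oxidised at the primary alcohol only with TEMPO (cat.)/PhI(OAc)2 in MeCN/H2O to (2S)-3-[2,4-bis(methoxymethoxy)phenyl]-2-hydroxypropanoic acid F5. F5 is esterified with MeI/KHCO3 in DMF and comes back to the route at 5.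

**Further compounds**
F1 | step 8 | 4-(benzylsulfanyl)-4'-O-benzylguibourtinidol, (2R,3R)-configured at C2/C3 with both C4 epimers | Oc1ccc2c(c1)O[C@H](c1ccc(OCc3ccccc3)cc1)[C@@H](O)C2SCc1ccccc1
F2 | step 6 | methyl (2S)-3-[2,4-bis(methoxymethoxy)phenyl]-2-[(tert-butyldimethylsilyl)oxy]propanoate | COC(=O)[C@@H](O[Si](C)(C)C(C)(C)C)Cc1ccc(OCOC)cc1OCOC
F3 | step 6 | (2S)-1-[4-(benzyloxy)phenyl]-3-[2,4-bis(methoxymethoxy)phenyl]-2-[(tert-butyldimethylsilyl)oxy]propan-1-ol, both C1 epimers | OC([C@@H](O[Si](C)(C)C(C)(C)C)Cc1ccc(OCOC)cc1OCOC)c1ccc(OCc2ccccc2)cc1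
F4 | step 2 | (2S)-3-[2,4-bis(methoxymethoxy)phenyl]propane-1,2-diol | OC[C@@H](O)Cc1ccc(OCOC)cc1OCOC
F5 | step 2 | (2S)-3-[2,4-bis(methoxymethoxy)phenyl]-2-hydroxypropanoic acid | OC(=O)[C@@H](O)Cc1ccc(OCOC)cc1OCOC
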